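**Plan**
- Retrosynthesis: the last cuts are the indole N1–sulfonyl bond and the pyrrole C5''–Br bond. Next comes the oxazole C2'–pyrrole C2'' bond (cross-coupling through a C2'–I handle).
- The oxazole is then opened across O1'–C2' and C4'–C5' to an indole-3-carbaldehyde and tosylmethyl isocyanide, and the C3–CHO bond leads back to 6-bromo-4-methoxyindole.
- Enabling feature: oxazole C5' carries indole C3, C4' bears only hydrogen, and C2' can be substituted later. This is the pattern an aldehyde carbon and the C–N=C unit of TosMIC deliver.
- Forward: the indole is bought, C3 is formylated, N1 is tosylated, and the oxazole (the only ring formed) is closed on the aldehyde. The pyrrole ring is attached intact at C2', then C5'' bromination and N-deprotection finish the route.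
- Stereochemistry: the target has no stereogenic element, so nothing has to be set. The two sp3 centres of the transient oxazoline disappear on aromatisation.

Key step: step 3

Remark on the chemistry: the target is achiral, so the single-enantiomer requirement needs no action. Ts is p-tolylsulfonyl. Compounds 1, 5 and 10 and the TMPZnCl·LiCl solution are taken as purchasable.

**Route**

Step 1
Reactants: 1 6-bromo-4-methoxy-1H-indole
Product: 3 6-bromo-4-methoxy-1H-indole-3-carbaldehyde, via C3-methyleneiminium salt 2 (not isolated)
Conditions: POCl3, DMF, 0 °C → 40 °C; then aq NaOH, 0 °C → rt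
Reagents that add atoms: N,N-dimethylformamide CN(C)C=O; water O
Why: Vilsmeier–Haack formylation, in which the chloroiminium ion from DMF/POCl3 is attacked by indole C3 (the most nucleophilic carbon of the 4-methoxyindole) and alkaline hydrolysis of iminium salt 2 releases the aldehyde without touching the aryl bromide or the methyl ether.

Step 2
Reactants: 3 6-bromo-4-methoxy-1H-indole-3-carbaldehyde
Product: 4 6-bromo-4-methoxy-1-tosyl-1H-indole-3-carbaldehyde
Conditions: NaH, THF, 0 °C; then TsCl, 0 °C → rt
Reagents that add atoms: p-toluenesulfonyl chloride Cc1ccc(S(=O)(=O)Cl)cc1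
Why: N-sulfonylation of the sodium indolide (the N–H is acidified by the 3-formyl group), which turns the vinylogous formamide into a normally electrophilic aryl aldehyde and masks N1 for the later base, metal and bromination steps.

Step 3
Reactants: 4 6-bromo-4-methoxy-1-tosyl-1H-indole-3-carbaldehyde; 5 tosylmethyl isocyanide (TosMIC)
Product: 7 5-(6-bromo-4-methoxy-1-tosyl-1H-indol-3-yl)oxazole, via 4-tosyl-2-oxazoline 6 (not isolated)
Conditions: TosMIC (1.2 equiv), DBU, DME, rt → 80 °C
Reagents that add atoms: none
Why: Van Leusen oxazole synthesis: DBU deprotonates the CH2 of 5 that is flanked by sulfonyl and isocyanide, and the carbanion adds to the aldehyde carbon of 4, forming C4'–C5'. The alkoxide then closes onto the isocyanide carbon in a 5-endo-dig cyclisation (O1'–C2'), and protonation gives the 4-tosyl-2-oxazoline 6. Base-induced loss of p-toluenesulfinate across C4'–C5' aromatises the ring and erases the two transient stereocentres of 6, so no stereocontrol is required. The closest known reaction type is the TosMIC annulation of aryl and heteroaryl aldehydes, indole-3-carbaldehydes included. Regiocontrol is built into the reagent (the aldehyde carbon becomes C5', C4' stays unsubstituted, C2' stays C–H), and chemoselectivity is secured by the N-sulfonyl group, which switches off the N1-to-formyl donation that the 4-methoxy group would reinforce, and by a non-nucleophilic amidine base in an aprotic ether, so that no alkoxide is present to strip the sulfonyl group. No transition metal is involved, so the C6–Br bond is not at risk.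

Step 4
Reactants: 7 5-(6-bromo-4-methoxy-1-tosyl-1H-indol-3-yl)oxazole
Product: 9 5-(6-bromo-4-methoxy-1-tosyl-1H-indol-3-yl)-2-iodooxazole, via oxazol-2-ylzinc chloride 8 (not isolated)
Conditions: TMPZnCl·LiCl, THF, 25 °C; then I2, THF, 0 °C → rt
Reagents that add atoms: iodine II
Why: Directed deprotonative zincation with a hindered zinc amide takes the most acidic C–H (oxazole C2', between O and N), the C–Zn species stays ring-closed instead of opening to an isocyano enolate so that iodinolysis places iodine at C2' only, and an amide base does not undergo halogen–metal exchange with the C6 bromide.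

Step 5
Reactants: 9 5-(6-bromo-4-methoxy-1-tosyl-1H-indol-3-yl)-2-iodooxazole; 10 1-Boc-pyrrole-2-boronic acid
Product: 11 tert-butyl 2-[5-(6-bromo-4-methoxy-1-tosyl-1H-indol-3-yl)oxazol-2-yl]-1H-pyrrole-1-carboxylate
Conditions: Pd(PPh3)4 (5 mol %), aq Na2CO3, DME, 70 °C, boronic acid in excess
Reagents that add atoms: none
Why: Suzuki–Miyaura coupling, in which Pd(0) should insert into the C2'–I bond of the electron-poor azole far faster than into the C6–Br bond of the electron-rich methoxyindole, while an excess of the Boc-stabilised 2-pyrrolylboronic acid at moderate temperature offsets protodeboronation.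

Step 6
Reactants: 11 tert-butyl 2-[5-(6-bromo-4-methoxy-1-tosyl-1H-indol-3-yl)oxazol-2-yl]-1H-pyrrole-1-carboxylate
Product: 12 6-bromo-4-methoxy-3-[2-(1H-pyrrol-2-yl)oxazol-5-yl]-1-tosyl-1H-indole
Conditions: TFA, CH2Cl2, 0 °C → rt
Reagents that add atoms: none
Why: Acidolytic carbamate cleavage (loss of the tert-butyl cation as isobutene, then decarboxylation), to which the N-sulfonyl indole, both carbon–halogen sites, the oxazole and the methyl ether are inert, the oxazolyl acceptor tempering the pyrrole against acid-induced oligomerisation.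

Step 7
Reactants: 12 6-bromo-4-methoxy-3-[2-(1H-pyrrol-2-yl)oxazol-5-yl]-1-tosyl-1H-indole
Product: 13 6-bromo-3-[2-(5-bromo-1H-pyrrol-2-yl)oxazol-5-yl]-4-methoxy-1-tosyl-1H-indole
Conditions: NBS (1.0 equiv), THF, −78 °C
Reagents that add atoms: N-bromosuccinimide O=C1CCC(=O)N1Br
Why: Electrophilic aromatic bromination, in which the free α-position C5'' of the N–H pyrrole is by far the most nucleophilic carbon of 12 (the 2-oxazolyl group conjugates and withdraws only weakly, and α-attack gives the better stabilised σ-complex), the indole is deactivated by its N-sulfonyl group, and one equivalent of NBS at low temperature limits dibromination.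

Step 8
Reactants: 13 6-bromo-3-[2-(5-bromo-1H-pyrrol-2-yl)oxazol-5-yl]-4-methoxy-1-tosyl-1H-indole
Product: 14 6-bromo-3-[2-(5-bromo-1H-pyrrol-2-yl)oxazol-5-yl]-4-methoxy-1H-indole
Conditions: aq NaOH, THF/MeOH, 50 °C; neutralise on work-up
Reagents that add atoms: none
Why: Nucleophilic cleavage of the N-sulfonyl indole by attack of hydroxide or methoxide at sulfur with expulsion of the stabilised indolide, the aryl and pyrrolyl bromides, the oxazole and the methyl ether being inert to aqueous alkali in the absence of a metal catalyst.

**Compound list**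
1 | 6-bromo-4-methoxy-1H-indole | COc1cc(Br)cc2[nH]ccc12 | starting material
2 | (6-bromo-4-methoxy-1H-indol-3-yl)methylene-dimethyliminium dichlorophosphate | COc1cc(Br)cc2[nH]cc(C=[N+](C)C)c12.[O-]P(=O)(Cl)Cl | intermediate (not isolated)
3 | 6-bromo-4-methoxy-1H-indole-3-carbaldehyde | COc1cc(Br)cc2[nH]cc(C=O)c12 | intermediate
4 | 6-bromo-4-methoxy-1-tosyl-1H-indole-3-carbaldehyde | COc1cc(Br)cc2n(S(=O)(=O)c3ccc(C)cc3)cc(C=O)c12 | intermediate
5 | tosylmethyl isocyanide | Cc1ccc(S(=O)(=O)C[N+]#[C-])cc1 | starting material
6 | 5-(6-bromo-4-methoxy-1-tosyl-1H-indol-3-yl)-4-tosyl-4,5-dihydrooxazole (racemic; both sp3 centres are lost in the same step) | COc1cc(Br)cc2n(S(=O)(=O)c3ccc(C)cc3)cc(C3OC=NC3S(=O)(=O)c3ccc(C)cc3)c12 | intermediate (not isolated)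
7 | 5-(6-bromo-4-methoxy-1-tosyl-1H-indol-3-yl)oxazole | COc1cc(Br)cc2n(S(=O)(=O)c3ccc(C)cc3)cc(-c3cnco3)c12 | intermediate
8 | [5-(6-bromo-4-methoxy-1-tosyl-1H-indol-3-yl)oxazol-2-yl]zinc chloride | COc1cc(Br)cc2n(S(=O)(=O)c3ccc(C)cc3)cc(-c3cnc([Zn]Cl)o3)c12 | intermediate (not isolated)
9 | 5-(6-bromo-4-methoxy-1-tosyl-1H-indol-3-yl)-2-iodooxazole | COc1cc(Br)cc2n(S(=O)(=O)c3ccc(C)cc3)cc(-c3cnc(I)o3)c12 | intermediate
10 | 1-Boc-pyrrole-2-boronic acid | CC(C)(C)OC(=O)n1cccc1B(O)O | starting material
11 | tert-butyl 2-[5-(6-bromo-4-methoxy-1-tosyl-1H-indol-3-yl)oxazol-2-yl]-1H-pyrrole-1-carboxylate | COc1cc(Br)cc2n(S(=O)(=O)c3ccc(C)cc3)cc(-c3cnc(-c4cccn4C(=O)OC(C)(C)C)o3)c12 | intermediate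
12 | 6-bromo-4-methoxy-3-[2-(1H-pyrrol-2-yl)oxazol-5-yl]-1-tosyl-1H-indole | COc1cc(Br)cc2n(S(=O)(=O)c3ccc(C)cc3)cc(-c3cnc(-c4ccc[nH]4)o3)c12 | intermediate
13 | 6-bromo-3-[2-(5-bromo-1H-pyrrol-2-yl)oxazol-5-yl]-4-methoxy-1-tosyl-1H-indole | COc1cc(Br)cc2n(S(=O)(=O)c3ccc(C)cc3)cc(-c3cnc(-c4ccc(Br)[nH]4)o3)c12 | intermediate
14 | 6-bromo-3-[2-(5-bromo-1H-pyrrol-2-yl)oxazol-5-yl]-4-methoxy-1H-indole | COc1cc(Br)cc2[nH]cc(-c3cnc(-c4ccc(Br)[nH]4)o3)c12 | target

**Step count and risks**
Total step count: 8. Longest linear sequence: 8 steps (1 → 14).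

Steps most likely to fail:

Step 3 (key step). The annulation base may strip the N-sulfonyl group before ring closure, the peri-methoxy-hindered aldehyde may react slowly enough for TosMIC to self-condense, or sulfinate elimination from the oxazoline may stall. The fallback inverts the order of protection and annulation. It sets out from 3, which would be heated with 5 and K2CO3 in MeOH (the classical protocol for unprotected indole-3-carbaldehydes, where no protecting group is exposed). This should give, through 5-(6-bromo-4-methoxy-1H-indol-3-yl)-4-tosyl-4,5-dihydrooxazole F1, the free oxazole 5-(6-bromo-4-methoxy-1H-indol-3-yl)oxazole F2. N-Tosylation of F2 (NaH, TsCl, THF, 0 °C; the indole N–H is far more acidic than oxazole C2'–H) comes back to the route at 7.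

Step 5. Protodeboronation of the 2-pyrrolylboronic acid and base-mediated erosion of the Boc group may outrun transmetalation, leaving reduced or unreacted iodide. The fallback inverts the polarity of the coupling and needs no base. It sets out from 7, which would be zincated to 8 as in step 4. Instead of being iodinated, 8 would be coupled in a Negishi reaction with tert-butyl 2-iodo-1H-pyrrole-1-carboxylate (Pd(dba)2, tri(2-furyl)phosphine, THF, 25–50 °C; aryl iodide insertion is preferred over the C6 bromide). The route is rejoined at 11.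

Step 7. Bromination may run past the mono stage or divide between pyrrole C5'' and C4'', and the 4-methoxy-activated benzo ring may compete. The fallback brominates at the carbamate stage instead. It sets out from 11, where the N-Boc group lowers the reactivity of the pyrrole and N-acyl pyrroles are known to brominate at the free α-position. NBS (THF, −78 → 0 °C) should give tert-butyl 2-bromo-5-[5-(6-bromo-4-methoxy-1-tosyl-1H-indol-3-yl)oxazol-2-yl]-1H-pyrrole-1-carboxylate F3. Acidolysis of F3 (TFA, CH2Cl2) returns to the route at 13.

**Further compounds**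
F1 | step 3 | 5-(6-bromo-4-methoxy-1H-indol-3-yl)-4-tosyl-4,5-dihydrooxazole (racemic, not isolated) | COc1cc(Br)cc2[nH]cc(C3OC=NC3S(=O)(=O)c3ccc(C)cc3)c12
F2 | step 3 | 5-(6-bromo-4-methoxy-1H-indol-3-yl)oxazole | COc1cc(Br)cc2[nH]cc(-c3cnco3)c12
F0 | step 5 | none | none
F3 | step 7 | tert-butyl 2-bromo-5-[5-(6-bromo-4-methoxy-1-tosyl-1H-indol-3-yl)oxazol-2-yl]-1H-pyrrole-1-carboxylate | COc1cc(Br)cc2n(S(=O)(=O)c3ccc(C)cc3)cc(-c3cnc(-c4ccc(Br)n4C(=O)OC(C)(C)C)o3)c12
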